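(All runs were generated by integration on assumed constants, and the scatter is random.)

**One step.** In a one-step world, L → Q, each L lost stands as Q. The epsilon run refuses that picture: at 2.00 min it has lost 68.5 % of its L and shows 30.5 % of Q.

| flask | L | J | temperature | remark | time |
|---|---|---|---|---|---|
| epsilon | 21 mM (in portions, 4) | 0.53 mM | 48 °C | run made earlier; portions every 6.0 s |  |
| theta | 21 mM (in portions, 4) | 0.79 mM | 86 °C | run made earlier; portions every 6.0 s |  |
| delta | 10 mM (in portions, 4) | 1.05 mM | 48 °C | run made earlier; portions every 6.0 s |  |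
| noon | 21 mM (in portions, 4) | 1.05 mM | 90 °C | the portions of L follow each other after 6.0 s, the first at the start | 2.0 min |
| winter | 21 mM (in portions, 4) | 1.05 mM | 60 °C | the portions of L follow each other after 6.0 s, the first at the start | 2.0 min |
| summer | 21 mM (in portions, 4) | 1.05 mM | 30 °C | the portions of L follow each other after 6.0 s, the first at the start | 2.0 min |
| dawn | 21 mM (in portions, 4) | 1.05 mM | 100 °C | the portions of L follow each other after 6.0 s, the first at the start | 2.0 min |

epsilon run (percent of the L charged)

| time / min | Q / % | L / % |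
|---|---|---|
| 0.417 | 7.6 | 80.2 |
| 0.833 | 16.8 | 58.8 |
| 1.33 | 25.0 | 43.2 |
| 2.00 | 30.5 | 31.5 |
| 2.50 | 32.5 | 26.7 |

theta run (percent of the L charged)

| time / s | Q / % | L / % |
|---|---|---|
| 10.0 | 20.4 | 16.5 |
| 12.0 | 21.5 | 14.2 |
| 20.0 | 38.8 | 28.7 |

delta run (percent of the L charged)

| time / min | Q / % | L / % |
|---|---|---|
| 0.333 | 5.8 | 85.0 |
| 0.667 | 13.1 | 66.3 |
| 0.833 | 16.8 | 59.2 |
| 1.50 | 25.9 | 40.2 |
| 2.50 | 31.2 | 27.7 |

(scatter of a reading: 0.5 percentage points)

- percent here means L units held: one Z counts as two
- what is said of Q includes Z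
- steps that have been proposed: L <-> Q; L + Q <-> Z; E <-> L; L + J -> X; L <-> G; Q <-> E
- in an amount of Q, one Z counts as one Q

- the flasks by amount of Q, in percent of the L charged, highest first, at 2.0 min (noon / winter / summer / dawn)
- the same order at 25 s (noon / winter / summer / dawn)
- the amount of Q, in percent of the L charged of the flask you put first, at 2.0 min
- the amount of Q, in percent of the L charged of the flask you put last, at 2.0 min

**Frozen share.** Epsilon gives 0.445 at 2.00 min for the Q share, cQ divided by the L lost, a selectivity read with the scatter of the readings. At 2.50 min it reads 0.443, so the two late readings of epsilon stand close together.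

**First objection.** The proposed step L + J → X can take L away, and J per L differs between runs: 0.0252 in epsilon, 0.105 in delta. Yet delta, whose charge of L differs too, reads 0.432 at 2.50 min, close to epsilon. Winter, at 0.0500, lies between them, so the share is carried over to it.

**Second objection.** The share isn't constant everywhere. Epsilon starts at 0.384 at 0.417 min, and theta, hot, reads 0.544 at 20.0 s. It is therefore used here for winter, at 60 °C against the 48 °C of epsilon, and not for the hotter flasks.

**Where L stops.** Equal half-minute drops of L in epsilon shrink at 1.01 min⁻¹, which, run on as one exponential, puts a floor near 19.4 %, an estimate from scattered readings. That floor is assumed to hold in winter and to be reached there by 2.0 min, though it was read at 48 °C. The share then gives winter 35.9 % of Q at 2.0 min.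

**The forecast.** It expects winter > noon > dawn > summer at 2.0 min and noon > dawn > winter > summer at 25 s, with 38 % for the first flask and 11 % for the last, saying “60 °C is nearly relaxed with little drain, so about 38%”. Its top stands above the value reckoned here.

**The flasks.** They give winter > noon > dawn > summer at 2.0 min and dawn > noon > winter > summer at 25 s, with 37.5 % in winter and 8.52 % in summer.

    L ⇌ Q (K = 1.40, k = 0.0170 s⁻¹, Ea = 82.0 kJ mol⁻¹, ΔH = 17.0 kJ mol⁻¹)
    L + Q ⇌ Z, settled at all times (K = 140 M⁻¹, ΔH = −27.0 kJ mol⁻¹)
    E ⇌ L (k = 0.00150 s⁻¹, Ea = 104 kJ mol⁻¹)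
    L + J → X (k = 4.00 M⁻¹ s⁻¹, Ea = 45.0 kJ mol⁻¹)
    L ⇌ G (K = 9.30, k = 0.00150 s⁻¹, Ea = 87.0 kJ mol⁻¹, ΔH = 34.0 kJ mol⁻¹)
    Q ⇌ E (K = 2.90, k = 0.00140 s⁻¹, Ea = 89.0 kJ mol⁻¹, ΔH = −59.0 kJ mol⁻¹)
    (constants at 60 °C)

**Share again.** Winter holds 17.3 % of L at 2.00 min, where the share gives 36.8 % of Q against 37.5 %, and winter read at 30 s holds 49.5 % of L, where it gives 22.5 % against 22.7 %. In winter the relaxation half-life of L and free Q by its own step, 0.396 min, is shorter than that of E and L, 1.52 min, and than that of free Q and E, 6.14 min.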